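**Retrosynthetic overview**

1. Eudesmane numbering is used (ring A = C1–C5 and C10; ring B = C5–C10; C3 angelate, C4 acetate and methyl, C7 isopropylidene, C8 ketone, C10 angular methyl; β = face of the C10 methyl). Target 24 ⇐ diol enone 20 by two esterifications ⇐ hydroxy diketone 14 by hydroxyl-directed reduction at C3 and acetone aldol/dehydration at C7.
2. 14 ⇐ acyclic selenoester 13 in one radical chain: ring B closes first through the C8–C9 bond (acyl radical onto the isopropenyl group), ring A second through the C10–C1 bond (tertiary radical onto the vinyl ketone).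
3. Enabling feature: in ring B the ketone carbon C8 is bonded to C9H2, which sits on the methyl-bearing quaternary C10, and C10 is linked through C1–C2 to the oxygenated C3 of ring A. This C8(=O)–C9–C10(CH3)–C1–C2–C3(O) array is what an acyl radical, a CH2=C(CH3)– group and a vinyl ketone give by two 6-endo closures.
4. 13 ⇐ δ-lactone 8 (a temporary ring tying the C4 oxygen to C8) by vinylation, selenolate ring opening and oxidation; 8 ⇐ epoxy alcohol 5 by isopropenyl–copper opening (sets C5; the epoxide oxygen becomes the C4 oxygen).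
5. 5 ⇐ ester 3 (Johnson–Claisen of 1 with 2) by allylic oxidation and Katsuki–Sharpless epoxidation, the only source of absolute configuration.

Key step: step 9

**Route**

Step 1
Reactants: 1 2-methylbut-3-en-2-ol; 2 triethyl orthoacetate
Product: 3 ethyl 5-methylhex-4-enoate
Conditions: EtCO2H (cat.), neat, 140 °C, EtOH distilled off
Reagents that add atoms: none
Why: Johnson–Claisen rearrangement; the mixed ketene acetal of the tertiary allylic alcohol undergoes a [3,3] shift to the γ,δ-unsaturated ester with the trisubstituted alkene, and no stereocentre is formed.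

Step 2
Reactants: 3 ethyl 5-methylhex-4-enoate
Product: 4 ethyl (4E)-6-hydroxy-5-methylhex-4-enoate
Conditions: SeO2 (cat.), t-BuOOH, CH2Cl2, rt
Reagents that add atoms: tert-butyl hydroperoxide CC(C)(C)OO
Why: SeO2 allylic oxidation (ene reaction then [2,3] shift) is selective for the (E)-methyl of a gem-dimethyl trisubstituted alkene, so the (E)-allylic alcohol should result with the ester untouched.

Step 3
Reactants: 4 ethyl (4E)-6-hydroxy-5-methylhex-4-enoate
Product: 5 ethyl 3-[(2R,3R)-3-(hydroxymethyl)-3-methyloxiran-2-yl]propanoate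
Conditions: Ti(OiPr)4 (cat.), D-(−)-diethyl tartrate (cat.), t-BuOOH, 4 Å MS, CH2Cl2, −20 °C
Reagents that add atoms: tert-butyl hydroperoxide CC(C)(C)OO
Why: Katsuki–Sharpless asymmetric epoxidation; D-(−)-tartrate delivers oxygen to the face that gives the (2R,3R)-epoxide (mirror image of the series obtained with the natural tartrate), which fixes the future C4 and the centre that is inverted to C5.

Step 4
Reactants: 5 ethyl 3-[(2R,3R)-3-(hydroxymethyl)-3-methyloxiran-2-yl]propanoate; 6 isopropenylmagnesium bromide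
Product: 8 (5R,6S)-6-(hydroxymethyl)-6-methyl-5-(prop-1-en-2-yl)oxan-2-one, via dihydroxy ester 7 (not isolated)
Conditions: 6 (excess), CuI (cat.), THF, −30 °C; aq NH4Cl; then TsOH (cat.), CH2Cl2, rt
Reagents that add atoms: none
Why: Copper-catalysed Grignard opening of a 2,3-epoxy alcohol by SN2 attack with inversion at the less substituted epoxide carbon sets C5, while the quaternary C4 keeps its C–O bond; acid then closes the six-membered lactone between the tertiary hydroxyl and the ester, masking both.

Step 5
Reactants: 8 (5R,6S)-6-(hydroxymethyl)-6-methyl-5-(prop-1-en-2-yl)oxan-2-one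
Product: 9 (2S,3R)-2-methyl-6-oxo-3-(prop-1-en-2-yl)oxane-2-carbaldehyde
Conditions: IBX, DMSO, rt
Reagents that add atoms: none
Why: IBX oxidation of the primary alcohol to the aldehyde; the α-carbon is quaternary, so nothing can epimerise, and lactone and alkene are inert.

Step 6
Reactants: 9 (2S,3R)-2-methyl-6-oxo-3-(prop-1-en-2-yl)oxane-2-carbaldehyde; 10 vinylmagnesium bromide
Product: 11 (5R,6S)-6-(1-hydroxyprop-2-en-1-yl)-6-methyl-5-(prop-1-en-2-yl)oxan-2-one (both carbinol epimers)
Conditions: 10, THF, −78 °C; aq NH4Cl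
Reagents that add atoms: none
Why: Grignard 1,2-addition to the aldehyde is much faster than attack on the lactone at −78 °C; the new carbinol centre is not controlled and is removed by oxidation in step 8.

Step 7
Reactants: 11 (5R,6S)-6-(1-hydroxyprop-2-en-1-yl)-6-methyl-5-(prop-1-en-2-yl)oxan-2-one
Product: 12 Se-phenyl (4R,5S)-5,6-dihydroxy-5-methyl-4-(prop-1-en-2-yl)oct-7-eneselenoate (both C6 epimers)
Conditions: Me2AlSePh (preformed, excess), CH2Cl2, 0 °C to rt; cold aq citric acid work-up; used at once
Reagents that add atoms: dimethylaluminium benzeneselenolate C[Al](C)[Se]c1ccccc1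
Why: Aluminium-selenolate acyl transfer (ester-to-selenoester exchange) opens the lactone at the acyl–oxygen bond, driven by a five-membered aluminium 1,2-diolate formed from the released tertiary alkoxide and its neighbour, which should also hold the ring open until the cold work-up.

Step 8
Reactants: 12 Se-phenyl (4R,5S)-5,6-dihydroxy-5-methyl-4-(prop-1-en-2-yl)oct-7-eneselenoate
Product: 13 Se-phenyl (4R,5S)-5-hydroxy-5-methyl-6-oxo-4-(prop-1-en-2-yl)oct-7-eneselenoate
Conditions: IBX, DMSO, rt; used at once
Reagents that add atoms: none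
Why: IBX oxidises the secondary allylic alcohol to the vinyl ketone without cleaving the 1,2-diol unit or touching the tertiary alcohol, and the neutral conditions should leave the selenoester intact.

Step 9
Reactants: 13 Se-phenyl (4R,5S)-5-hydroxy-5-methyl-6-oxo-4-(prop-1-en-2-yl)oct-7-eneselenoate
Product: 14 (1S,4aR,8aR)-1-hydroxy-1,4a-dimethylhexahydronaphthalene-2,6(1H,3H)-dione (trans-decalin; 4α-OH, 4β-CH3, 10β-CH3, 5α-H, ketones at C3 and C8)
Conditions: 13, Bu3SnH and AIBN (cat.) in PhH added together by syringe pump to PhH at 80 °C (high dilution)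
Reagents that add atoms: none
Why: Bu3Sn• takes PhSe from 13 to give the C8 acyl radical, which closes ring B by 6-endo-trig attack on C9, the CH2 terminus of the isopropenyl group, leaving a tertiary radical at C10; this nucleophilic radical closes ring A by 6-endo-trig conjugate addition to C1 of the vinyl ketone, and the C2 α-keto radical takes hydrogen from Bu3SnH to carry the chain. The closest known reaction type is the acyl-radical cascade of polyene selenoesters by consecutive 6-endo-trig closures, which gives trans-fused angular-methyl decalones. The one new stereocentre, C10, is controlled by the existing C5 centre: ring B reacts as a chair with the C5 side chain equatorial, and ring A forms through a chair-like transition state in which the new C10–C1 bond is equatorial and the C10 methyl axial (trans fusion), the C4 centre then carrying its methyl axial and its hydroxyl equatorial. The step needs 6-endo over 5-exo closure twice, secured for ring B by the methyl on C10 (a 5-exo adduct would in any case ring-expand by 1,2-acyl shift to the same C10 radical) and for ring A by polarity, since only the terminal carbon of the enone accepts a nucleophilic radical. It also needs both closures to outrun hydrogen transfer, loss of CO and thermal re-lactonisation, secured by low stationary concentrations of stannane and substrate and by the slow decarbonylation of a primary-alkyl acyl radical.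

Step 10
Reactants: 14 (1S,4aR,8aR)-1-hydroxy-1,4a-dimethylhexahydronaphthalene-2,6(1H,3H)-dione
Product: 15 (4aR,5S,6S,8aR)-5,6-dihydroxy-5,8a-dimethyloctahydronaphthalen-2(1H)-one (3β,4α-diol, 8-ketone)
Conditions: Me4NBH(OAc)3, MeCN/AcOH, −30 °C
Reagents that add atoms: none
Why: Saksena–Evans hydroxyl-directed reduction; the 4α-hydroxyl binds boron and delivers hydride to C3 from the α-face (also the axial trajectory, the β-face being shielded by the axial 4-methyl), giving the equatorial 3β-alcohol trans to the C4 oxygen, while the C8 ketone has no directing hydroxyl and should not be reduced.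

Step 11
Reactants: 15 (4aR,5S,6S,8aR)-5,6-dihydroxy-5,8a-dimethyloctahydronaphthalen-2(1H)-one
Product: 16 trimethyl{[(4aR,5S,6S,8aR)-5,8a-dimethyl-5,6-bis(trimethylsilyloxy)-1,4,4a,5,6,7,8,8a-octahydronaphthalen-2-yl]oxy}silane
Conditions: Me3SiOTf (excess), Et3N, CH2Cl2, 0 °C
Reagents that add atoms: trimethylsilyl trifluoromethanesulfonate C[Si](C)(C)OS(=O)(=O)C(F)(F)F
Why: Soft enolisation silylates both hydroxyls and converts the C8 ketone into the enol silane toward C7, because C9 is a neopentyl-type CH2 next to the quaternary C10 and the C7–C8 enol is the favoured one in a trans-fused decalone of this substitution.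

Step 12
Reactants: 16 trimethyl{[(4aR,5S,6S,8aR)-5,8a-dimethyl-5,6-bis(trimethylsilyloxy)-1,4,4a,5,6,7,8,8a-octahydronaphthalen-2-yl]oxy}silane; 17 acetone
Product: 20 (4aR,5S,6S,8aR)-5,6-dihydroxy-5,8a-dimethyl-3-(propan-2-ylidene)octahydronaphthalen-2(1H)-one, via silylated aldol 18 (not isolated), via triol ketone 19 (not isolated)
Conditions: 17, TiCl4, CH2Cl2, −78 °C; then 2 M aq HCl, THF, 45 °C
Reagents that add atoms: none
Why: Mukaiyama aldol addition to acetone at C7, then acid removes the silyl ethers and dehydrates the tertiary β-hydroxy ketone to the conjugated tetrasubstituted isopropylidene ketone, which destroys the transient C7 stereocentre.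

Step 13
Reactants: 20 (4aR,5S,6S,8aR)-5,6-dihydroxy-5,8a-dimethyl-3-(propan-2-ylidene)octahydronaphthalen-2(1H)-one; 21 angelic acid
Product: 23 (1S,2S,4aR,8aR)-1-hydroxy-1,4a-dimethyl-6-oxo-7-(propan-2-ylidene)decahydronaphthalen-2-yl (2Z)-2-methylbut-2-enoate, via mixed anhydride 22 (not isolated)
Conditions: 21, 2,4,6-trichlorobenzoyl chloride, Et3N, PhMe, rt; then 20, PhMe, 80 °C
Reagents that add atoms: 2,4,6-trichlorobenzoyl chloride O=C(Cl)c1c(Cl)cc(Cl)cc1Cl (its atoms are kept only in intermediate 22)
Why: Yamaguchi esterification through the mixed anhydride acylates only the secondary equatorial 3β-hydroxyl (the tertiary 4-hydroxyl is too hindered), and leaving out a nucleophilic catalyst should keep the (Z)-angelate from isomerising to the tiglate.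

Step 14
Reactants: 23 (1S,2S,4aR,8aR)-1-hydroxy-1,4a-dimethyl-6-oxo-7-(propan-2-ylidene)decahydronaphthalen-2-yl (2Z)-2-methylbut-2-enoate
Product: 24 (1S,2S,4aR,8aR)-1-acetoxy-1,4a-dimethyl-6-oxo-7-(propan-2-ylidene)decahydronaphthalen-2-yl (2Z)-2-methylbut-2-enoate (3β-angeloyloxy-4α-acetoxyeudesm-7(11)-en-8-one)
Conditions: Ac2O, Sc(OTf)3 (cat.), MeCN, −20 °C
Reagents that add atoms: acetic anhydride CC(=O)OC(C)=O
Why: Lewis-acid-catalysed acetylation with Ac2O, a known way to acetylate hindered tertiary alcohols at low temperature without elimination, and the enone and the angelate should be tolerated.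

**Compound list**

1 | 2-methylbut-3-en-2-ol | CC(C)(O)C=C | starting material
2 | triethyl orthoacetate | CCOC(C)(OCC)OCC | starting material
3 | ethyl 5-methylhex-4-enoate | CCOC(=O)CCC=C(C)C | intermediate
4 | ethyl (4E)-6-hydroxy-5-methylhex-4-enoate | CCOC(=O)CC/C=C(\C)CO | intermediate
5 | ethyl 3-[(2R,3R)-3-(hydroxymethyl)-3-methyloxiran-2-yl]propanoate | OC[C@@]1(C)O[C@@H]1CCC(=O)OCC | intermediate
6 | isopropenylmagnesium bromide | CC(=C)[Mg]Br | starting material
7 | ethyl (4R,5S)-5,6-dihydroxy-5-methyl-4-(prop-1-en-2-yl)hexanoate (formed in the flask, not isolated) | OC[C@@](C)(O)[C@@H](C(C)=C)CCC(=O)OCC | intermediate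
8 | (5R,6S)-6-(hydroxymethyl)-6-methyl-5-(prop-1-en-2-yl)oxan-2-one | OC[C@@]1(C)OC(=O)CC[C@@H]1C(C)=C | intermediate
9 | (2S,3R)-2-methyl-6-oxo-3-(prop-1-en-2-yl)oxane-2-carbaldehyde | O=C[C@@]1(C)OC(=O)CC[C@@H]1C(C)=C | intermediate
10 | vinylmagnesium bromide | C=C[Mg]Br | starting material
11 | (5R,6S)-6-(1-hydroxyprop-2-en-1-yl)-6-methyl-5-(prop-1-en-2-yl)oxan-2-one (both carbinol epimers) | C=CC(O)[C@@]1(C)OC(=O)CC[C@@H]1C(C)=C | intermediate
12 | Se-phenyl (4R,5S)-5,6-dihydroxy-5-methyl-4-(prop-1-en-2-yl)oct-7-eneselenoate (both C6 epimers) | C=CC(O)[C@@](C)(O)[C@@H](C(C)=C)CCC(=O)[Se]c1ccccc1 | intermediate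
13 | Se-phenyl (4R,5S)-5-hydroxy-5-methyl-6-oxo-4-(prop-1-en-2-yl)oct-7-eneselenoate | C=CC(=O)[C@@](C)(O)[C@@H](C(C)=C)CCC(=O)[Se]c1ccccc1 | intermediate
14 | (1S,4aR,8aR)-1-hydroxy-1,4a-dimethylhexahydronaphthalene-2,6(1H,3H)-dione | O=C1CC[C@]2(C)CC(=O)CC[C@H]2[C@]1(C)O | intermediate
15 | (4aR,5S,6S,8aR)-5,6-dihydroxy-5,8a-dimethyloctahydronaphthalen-2(1H)-one | O[C@H]1CC[C@]2(C)CC(=O)CC[C@H]2[C@]1(C)O | intermediate
16 | trimethyl{[(4aR,5S,6S,8aR)-5,8a-dimethyl-5,6-bis(trimethylsilyloxy)-1,4,4a,5,6,7,8,8a-octahydronaphthalen-2-yl]oxy}silane | C[Si](C)(C)O[C@H]1CC[C@]2(C)CC(O[Si](C)(C)C)=CC[C@H]2[C@]1(C)O[Si](C)(C)C | intermediate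
17 | acetone | CC(C)=O | starting material
18 | (4aR,5S,6S,8aR)-3-(2-hydroxypropan-2-yl)-5,8a-dimethyl-5,6-bis(trimethylsilyloxy)octahydronaphthalen-2(1H)-one (C3 epimers; formed in the flask, not isolated) | C[Si](C)(C)O[C@H]1CC[C@]2(C)CC(=O)C(C(C)(C)O)C[C@H]2[C@]1(C)O[Si](C)(C)C | intermediate
19 | (4aR,5S,6S,8aR)-5,6-dihydroxy-3-(2-hydroxypropan-2-yl)-5,8a-dimethyloctahydronaphthalen-2(1H)-one (C3 epimers; formed in the flask, not isolated) | O[C@H]1CC[C@]2(C)CC(=O)C(C(C)(C)O)C[C@H]2[C@]1(C)O | intermediate
20 | (4aR,5S,6S,8aR)-5,6-dihydroxy-5,8a-dimethyl-3-(propan-2-ylidene)octahydronaphthalen-2(1H)-one | O[C@H]1CC[C@]2(C)CC(=O)C(=C(C)C)C[C@H]2[C@]1(C)O | intermediate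
21 | angelic acid, (2Z)-2-methylbut-2-enoic acid | C/C=C(/C)C(=O)O | starting material
22 | (2Z)-2-methylbut-2-enoic 2,4,6-trichlorobenzoic anhydride (formed in the flask, not isolated) | C/C=C(/C)C(=O)OC(=O)c1c(Cl)cc(Cl)cc1Cl | intermediate
23 | (1S,2S,4aR,8aR)-1-hydroxy-1,4a-dimethyl-6-oxo-7-(propan-2-ylidene)decahydronaphthalen-2-yl (2Z)-2-methylbut-2-enoate | C/C=C(/C)C(=O)O[C@H]1CC[C@]2(C)CC(=O)C(=C(C)C)C[C@H]2[C@]1(C)O | intermediate
24 | (1S,2S,4aR,8aR)-1-acetoxy-1,4a-dimethyl-6-oxo-7-(propan-2-ylidene)decahydronaphthalen-2-yl (2Z)-2-methylbut-2-enoate | C/C=C(/C)C(=O)O[C@H]1CC[C@]2(C)CC(=O)C(=C(C)C)C[C@H]2[C@]1(C)OC(C)=O | target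

**Step count and risks**

Total step count: 14. Longest linear sequence: 14 steps (1 to 24).

Steps most likely to fail:

1. Step 9. What may go wrong: hydrogen transfer from the stannane to the tertiary C10 radical before ring A closes, or addition of the stannyl radical to the vinyl ketone, so that the chain stops at a monocyclic ketone. The fallback sets out from 12 and comes back at 14; it closes the rings one at a time and uses no stoichiometric hydrogen-atom donor. Both hydroxyls of 12 are silylated (Et3SiOTf, 2,6-lutidine) to the bis(triethylsilyl) ether F1, and the selenoester is reduced to the aldehyde F2 (Bu3SnH, Pd(PPh3)4). Ring B is then closed, again through the C8–C9 bond, by the Me2AlCl-promoted intramolecular carbonyl-ene reaction of the aldehyde with the isopropenyl group (hydrogen taken from its methyl), giving the methylenecyclohexanol F3. Bu4NF removes the silyl groups to give the triol F4, and IBX oxidises both secondary alcohols to the methylene diketone F5. Ring A is closed by the Fe(acac)3/PhSiH3 hydrogen-atom-transfer reductive coupling of the exocyclic methylene with the vinyl ketone: hydrogen adds to the CH2 terminus, which becomes the C10 methyl, and the tertiary C10 radical adds to C1, giving 14.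

2. Step 4. What may go wrong: slow SN2 attack of the bulky alkenyl–copper reagent at the epoxide carbon next to the quaternary centre, so that addition to the ester or base-induced epoxide migration takes over. The fallback sets out from 5 and comes back at 8. The small, linear aluminium acetylide Et2AlC≡CSiMe3 (from Me3SiC≡CH, BuLi, Et2AlCl) opens the 2,3-epoxy alcohol at the carbon remote from the hydroxymethyl group with inversion, and acid-catalysed lactonisation gives the silylalkynyl lactone F6. Bu4NF/AcOH gives the ethynyl lactone F7. Negishi carboalumination (Me3Al, Cp2ZrCl2 (cat.), CH2Cl2) followed by protonolysis turns the ethynyl group into the isopropenyl group, giving 8.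

3. Step 12. What may go wrong: partial enolisation toward C9, reversal of the acetone aldol, or acid-induced ionisation and rearrangement at the tertiary C4 carbinol during the dehydration. The fallback sets out from 15 and comes back at 20. The diol is capped as the bis(triethylsilyl) ether F8 (Et3SiOTf, 2,6-lutidine). The kinetic lithium enolate (LDA, THF, −78 °C, deprotonation at the unhindered C7) is transmetalated with ZnCl2 and added to acetone to give the aldol F9. Dehydration under basic conditions (SOCl2, pyridine, 0 °C, then DBU to bring the double bond into conjugation) gives the isopropylidene ketone F10, and Bu4NF removes the silyl groups, giving 20.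

**Further compounds**

F1 | step 9 | Se-phenyl (4R,5S)-5-methyl-4-(prop-1-en-2-yl)-5,6-bis(triethylsilyloxy)oct-7-eneselenoate (C6 epimers) | C=CC(O[Si](CC)(CC)CC)[C@@](C)(O[Si](CC)(CC)CC)[C@@H](C(C)=C)CCC(=O)[Se]c1ccccc1
F2 | step 9 | (4R,5S)-5-methyl-4-(prop-1-en-2-yl)-5,6-bis(triethylsilyloxy)oct-7-enal (C6 epimers) | C=CC(O[Si](CC)(CC)CC)[C@@](C)(O[Si](CC)(CC)CC)[C@@H](C(C)=C)CCC=O
F3 | step 9 | (4R)-4-[(2S)-2,3-bis(triethylsilyloxy)pent-4-en-2-yl]-3-methylidenecyclohexan-1-ol (carbinol epimers) | C=CC(O[Si](CC)(CC)CC)[C@@](C)(O[Si](CC)(CC)CC)[C@@H]1CCC(O)CC1=C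
F4 | step 9 | (4R)-4-[(2S)-2,3-dihydroxypent-4-en-2-yl]-3-methylidenecyclohexan-1-ol (carbinol epimers) | C=CC(O)[C@@](C)(O)[C@@H]1CCC(O)CC1=C
F5 | step 9 | (4R)-4-[(2S)-2-hydroxy-3-oxopent-4-en-2-yl]-3-methylidenecyclohexan-1-one | C=CC(=O)[C@@](C)(O)[C@@H]1CCC(=O)CC1=C
F6 | step 4 | (5R,6S)-6-(hydroxymethyl)-6-methyl-5-[(trimethylsilyl)ethynyl]oxan-2-one | OC[C@@]1(C)OC(=O)CC[C@@H]1C#C[Si](C)(C)C
F7 | step 4 | (5R,6S)-5-ethynyl-6-(hydroxymethyl)-6-methyloxan-2-one | OC[C@@]1(C)OC(=O)CC[C@@H]1C#C
F8 | step 12 | (4aR,5S,6S,8aR)-5,8a-dimethyl-5,6-bis(triethylsilyloxy)octahydronaphthalen-2(1H)-one | CC[Si](CC)(CC)O[C@H]1CC[C@]2(C)CC(=O)CC[C@H]2[C@]1(C)O[Si](CC)(CC)CC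
F9 | step 12 | (4aR,5S,6S,8aR)-3-(2-hydroxypropan-2-yl)-5,8a-dimethyl-5,6-bis(triethylsilyloxy)octahydronaphthalen-2(1H)-one (C3 epimers) | CC[Si](CC)(CC)O[C@H]1CC[C@]2(C)CC(=O)C(C(C)(C)O)C[C@H]2[C@]1(C)O[Si](CC)(CC)CC
F10 | step 12 | (4aR,5S,6S,8aR)-5,8a-dimethyl-3-(propan-2-ylidene)-5,6-bis(triethylsilyloxy)octahydronaphthalen-2(1H)-one | CC[Si](CC)(CC)O[C@H]1CC[C@]2(C)CC(=O)C(=C(C)C)C[C@H]2[C@]1(C)O[Si](CC)(CC)CC
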